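**Retrosynthetic overview**
1. Target 22 ← desilylation ← Evans–Tishchenko reduction of β-hydroxy enone 18 with angelaldehyde 20: the bought C10 centre sets C8 (1,3-anti) and the C10 angelate is installed in the same event.
2. 18 ← C8–C9 bond by a light-driven decatungstate/nickel coupling of the formyl C–H of enal 14 with chiral-pool epoxide 16 (from methyl (R)-glycidate, L-serine series).
3. 14 ← allylic oxidation of the isopropenyl methyl; C4/C5 trans-diol ← hydroxyl-directed epoxidation and trans-diaxial hydrolysis; C3 ← Luche reduction and angeloylation; C2 ← α′-hydroxylation of (S)-carvone and Mitsunobu inversion.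
4. Stereocontrol: C1 is bought in (S)-carvone and relays to C2, C3, C4 and C5; C10 is bought in the glycidate and relays to C8.
5. Ring order: the only carbocycle comes with carvone; the only ring made is the transient C4–C5 epoxide (step 5), opened again in step 6.

Assumption: the SMILES defines the target as (1R,2S,3S,4R,5S,8R,10R) with two (Z)-2-methylbut-2-enoyl (angeloyl, Ang) esters. Locants used below: ring C1 (carries the chain), C2 (OH), C3 (OAng), C4 (C(CH3)OH), C5 (OH), C6; chain C7 (=CH2), C8 (OH), C9, C10 (OAng), C11 (C(CH3)2OH).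

**Step 1**
Reactants: 1 (S)-(+)-carvone
Product: 3 (5R,6R)-6-hydroxy-2-methyl-5-(prop-1-en-2-yl)cyclohex-2-en-1-one (trans-6-hydroxycarvone), via lithium dienolate 2 (not isolated)
Conditions: LiN(iPr)2, THF, −78 °C; then racemic 2-(phenylsulfonyl)-3-phenyloxaziridine, −78 °C
Reagents that add atoms: 2-(phenylsulfonyl)-3-phenyloxaziridine, O=S(=O)(N1OC1c1ccccc1)c1ccccc1
Why: Kinetic deprotonation at the α′-methylene (C2) gives the cross-conjugated dienolate, which the N-sulfonyloxaziridine oxidises (Davis enolate hydroxylation) on the face away from the adjacent isopropenyl group, so C2–OH is expected trans to the bought C1 centre; any minor cis epimer is 5 itself and is added after step 2.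

**Step 2**
Reactants: 3 trans-6-hydroxycarvone
Product: 5 (5R,6S)-6-hydroxy-2-methyl-5-(prop-1-en-2-yl)cyclohex-2-en-1-one (cis-6-hydroxycarvone), via cis formate 4 (not isolated)
Conditions: PPh3, DIAD, HCO2H, THF, 0 °C to rt; then NaHCO3, MeOH, 0 °C
Reagents that add atoms: formic acid, O=CO
Why: Mitsunobu reaction: formate displaces the α-keto oxyphosphonium by SN2 with inversion, placing the C2 oxygen cis to the C1 isopropenyl group, and the labile formate is methanolysed in the same pot.

**Step 3**
Reactants: 5 cis-6-hydroxycarvone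
Product: 6 (5R,6S)-6-[(tert-butyldimethylsilyl)oxy]-2-methyl-5-(prop-1-en-2-yl)cyclohex-2-en-1-one
Conditions: TBSCl, imidazole, DMF, rt
Reagents that add atoms: tert-butyldimethylsilyl chloride, CC(C)(C)[Si](C)(C)Cl
Why: Standard silylation; unlike an ester the silyl ether does not migrate to O3 under the later acylation conditions, and it stops the cis C2 oxygen from closing a lactol or lactone onto the C8 carbonyl made in step 7.

**Step 4**
Reactants: 6
Product: 7 (1R,5R,6S)-6-[(tert-butyldimethylsilyl)oxy]-2-methyl-5-(prop-1-en-2-yl)cyclohex-2-en-1-ol (C3–OH, C2–OTBS and C1 isopropenyl all cis)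
Conditions: NaBH4, CeCl3·7H2O, MeOH, −78 °C
Reagents that add atoms: none
Why: Luche 1,2-reduction: hydride adds to the enone carbonyl from the face opposite the C1 and C2 substituents (as carvone gives cis-carveol), so the C3 carbinol is cis to both.

**Step 5**
Reactants: 7
Product: 8 epoxy alcohol (7 with the C4–C5 alkene converted into an epoxide whose oxygen is cis to C3–OH, C2–OTBS and the C1 isopropenyl group)
Conditions: VO(acac)2 (3 mol%), t-BuOOH, CH2Cl2, 0 °C to rt
Reagents that add atoms: tert-butyl hydroperoxide, CC(C)(C)OO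
Why: Vanadium-catalysed hydroxyl-directed epoxidation delivers oxygen to the ring alkene on the face of the allylic C3 hydroxyl and leaves the isolated isopropenyl alkene untouched.

**Step 6**
Reactants: 8 epoxy alcohol; 9 angelic acid
Product: 12 (1R,2S,3S,4R,5S)-configured ring diol (C1 isopropenyl, C2–OTBS, C3–OAng, C4(CH3)–OH, C5–OH), via mixed anhydride 10 (not isolated), via epoxy angelate 11 (not isolated)
Conditions: 9, 2,4,6-trichlorobenzoyl chloride, Et3N, THF, rt, filter; then 8, DMAP, toluene, 80 °C; then HClO4 (5 mol%), THF/H2O 4:1, 0 °C to rt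
Reagents that add atoms: water, O
Why: Yamaguchi esterification acylates the only free hydroxyl with retention of the Z alkene; aqueous acid then opens the epoxide by Fürst–Plattner trans-diaxial attack of water at the secondary C5 (inversion), the tertiary C4–O bond staying intact, so C4–OH remains cis and C5–OH becomes trans to the other ring substituents.

**Step 7**
Reactants: 12
Product: 14 enal (12 with the isopropenyl methyl oxidised to CHO; a 2-substituted acrolein, C8 aldehyde), via allylic alcohol 13 (not isolated)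
Conditions: SeO2 (20 mol%), t-BuOOH, CH2Cl2, rt; then MnO2, CH2Cl2, rt
Reagents that add atoms: tert-butyl hydroperoxide, CC(C)(C)OO
Why: Selenium dioxide allylic oxidation (ene reaction then 2,3-sigmatropic shift) attacks only the electron-rich 1,1-disubstituted alkene and oxidises its methyl group (the angelate alkene is electron-poor); MnO2 then takes the primary allylic alcohol to the enal without touching the ring carbinols.

**Step 8**
Reactants: 15 methyl (R)-glycidate
Product: 16 (R)-2-(oxiran-2-yl)propan-2-ol
Conditions: MeMgBr (2.2 equiv), THF, −78 to −40 °C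
Reagents that add atoms: methylmagnesium bromide, C[Mg]Br
Why: Double Grignard addition to the ester is faster than epoxide opening at low temperature and does not touch the bought stereocentre (the future C10).

**Step 9**
Reactants: 14 enal; 16 epoxy alcohol
Product: 18 β-hydroxy enone (C8 ketone conjugated to the C7 methylene, (10R)-C10–OH, C11–OH; ring as in 12), via bromohydrin 17 (not isolated)
Conditions: (nBu4N)4[W10O32] (2 mol%), NiBr2(dme) (10 mol%), 4,4′-di-tert-butyl-2,2′-bipyridine (12 mol%), 2,4,6-collidinium bromide (30 mol%), 16 (2 equiv), MeCN, 390 nm LEDs, rt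
Reagents that add atoms: none
Why: Proposed new method: excited decatungstate abstracts the formyl hydrogen of 14 to give an acyl radical; the stored proton is relayed as HBr through collidinium bromide and opens epoxide 16 at its CH2 terminus to bromohydrin 17; zerovalent nickel (regenerated by the reduced decatungstate) adds to the C–Br bond, captures the acyl radical and reductively eliminates the C8–C9 bond, returning bromide, so aldehyde plus epoxide give the β-hydroxy ketone with no stoichiometric reagent and with C10 untouched; the closest known reactions are nickel/hydrogen-atom-transfer photocatalytic coupling of aldehyde C–H bonds with alkyl bromides and nickel-catalysed halide-relay coupling of epoxides with aryl halides.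

**Step 10**
Reactants: 9 angelic acid
Product: 19 angelyl alcohol, (Z)-2-methylbut-2-en-1-ol
Conditions: LiAlH4, Et2O, 0 °C
Reagents that add atoms: none
Why: Hydride reduction of the conjugated acid to the allylic alcohol leaves the trisubstituted alkene and its Z geometry intact.

**Step 11**
Reactants: 19
Product: 20 angelaldehyde, (Z)-2-methylbut-2-enal
Conditions: MnO2, CH2Cl2, 0 °C, filtered solution used at once
Reagents that add atoms: none
Why: Neutral MnO2 oxidation of the allylic alcohol gives the Z enal, and immediate use limits isomerisation to tiglaldehyde.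

**Step 12**
Reactants: 18 β-hydroxy enone; 20 angelaldehyde
Product: 21 2-O-TBS ether of the target ((8R)-C8–OH, (10R)-C10–OAng)
Conditions: SmI2 (30 mol%), 20 (5 equiv), THF, −10 °C
Reagents that add atoms: none
Why: Evans–Tishchenko reduction: the C10 hydroxyl forms a samarium-bound hemiacetal with 20 and delivers its hydride to the C8 ketone through a chair-like six-membered transition state, giving the 1,3-anti (8R) carbinol while the aldehyde ends up as the C10 angelate, so C8 is set by the bought C10 centre and the second ester is placed regiospecifically.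

**Step 13**
Reactants: 21
Product: 22 CNP0108485.1 (target)
Conditions: HF·pyridine, pyridine/THF, 0 °C to rt
Reagents that add atoms: none
Why: Fluoride-driven Si–O cleavage under mildly acidic conditions that do not hydrolyse the two angelates or promote acyl migration.

**Compound list**
1 | (S)-(+)-carvone | C=C(C)[C@H]1CC=C(C)C(=O)C1 | starting material
2 | lithium cross-conjugated dienolate of 1 | [Li+].C=C(C)[C@H]1CC=C(C)C([O-])=C1 | intermediate
3 | (5R,6R)-6-hydroxy-2-methyl-5-(prop-1-en-2-yl)cyclohex-2-en-1-one | C=C(C)[C@H]1CC=C(C)C(=O)[C@@H]1O | intermediate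
4 | (1S,6R)-3-methyl-2-oxo-6-(prop-1-en-2-yl)cyclohex-3-en-1-yl formate | C=C(C)[C@H]1CC=C(C)C(=O)[C@H]1OC=O | intermediate
5 | (5R,6S)-6-hydroxy-2-methyl-5-(prop-1-en-2-yl)cyclohex-2-en-1-one | C=C(C)[C@H]1CC=C(C)C(=O)[C@H]1O | intermediate
6 | (5R,6S)-6-[(tert-butyldimethylsilyl)oxy]-2-methyl-5-(prop-1-en-2-yl)cyclohex-2-en-1-one | C=C(C)[C@H]1CC=C(C)C(=O)[C@H]1O[Si](C)(C)C(C)(C)C | intermediate
7 | (1R,5R,6S)-6-[(tert-butyldimethylsilyl)oxy]-2-methyl-5-(prop-1-en-2-yl)cyclohex-2-en-1-ol | C=C(C)[C@H]1CC=C(C)[C@@H](O)[C@H]1O[Si](C)(C)C(C)(C)C | intermediate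
8 | C4–C5 epoxide of 7, epoxide oxygen cis to C3–OH, C2–OTBS and C1 isopropenyl | C=C(C)[C@H]1C[C@H]2O[C@@]2(C)[C@@H](O)[C@H]1O[Si](C)(C)C(C)(C)C | intermediate
9 | angelic acid, (Z)-2-methylbut-2-enoic acid | C/C=C(/C)C(=O)O | starting material
10 | angelic 2,4,6-trichlorobenzoic anhydride | C/C=C(/C)C(=O)OC(=O)c1c(Cl)cc(Cl)cc1Cl | intermediate
11 | C3 angelate of 8 | C=C(C)[C@H]1C[C@H]2O[C@@]2(C)[C@@H](OC(=O)/C(C)=C\C)[C@H]1O[Si](C)(C)C(C)(C)C | intermediate
12 | (1R,2S,3S,4R,5S) ring diol: C1 isopropenyl, C2–OTBS, C3–OAng, C4(CH3)–OH, C5–OH | C=C(C)[C@H]1C[C@H](O)[C@@](C)(O)[C@@H](OC(=O)/C(C)=C\C)[C@H]1O[Si](C)(C)C(C)(C)C | intermediate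
13 | C8 allylic alcohol derived from 12 | C=C(CO)[C@H]1C[C@H](O)[C@@](C)(O)[C@@H](OC(=O)/C(C)=C\C)[C@H]1O[Si](C)(C)C(C)(C)C | intermediate
14 | C8 enal derived from 12 | C=C(C=O)[C@H]1C[C@H](O)[C@@](C)(O)[C@@H](OC(=O)/C(C)=C\C)[C@H]1O[Si](C)(C)C(C)(C)C | intermediate
15 | methyl (R)-glycidate, methyl (2R)-oxirane-2-carboxylate | COC(=O)[C@H]1CO1 | starting material
16 | (R)-2-(oxiran-2-yl)propan-2-ol | CC(C)(O)[C@H]1CO1 | intermediate
17 | (S)-1-bromo-3-methylbutane-2,3-diol | CC(C)(O)[C@H](O)CBr | intermediate
18 | β-hydroxy enone: C8 ketone, (10R)-OH, C11–OH, ring as in 12 | C=C(C(=O)C[C@@H](O)C(C)(C)O)[C@H]1C[C@H](O)[C@@](C)(O)[C@@H](OC(=O)/C(C)=C\C)[C@H]1O[Si](C)(C)C(C)(C)C | intermediate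
19 | angelyl alcohol, (Z)-2-methylbut-2-en-1-ol | C/C=C(/C)CO | intermediate
20 | angelaldehyde, (Z)-2-methylbut-2-enal | C/C=C(/C)C=O | intermediate
21 | 2-O-TBS ether of the target | C=C([C@H](O)C[C@@H](OC(=O)/C(C)=C\C)C(C)(C)O)[C@H]1C[C@H](O)[C@@](C)(O)[C@@H](OC(=O)/C(C)=C\C)[C@H]1O[Si](C)(C)C(C)(C)C | intermediate
22 | CNP0108485.1 | C=C([C@H](O)C[C@@H](OC(=O)/C(C)=C\C)C(C)(C)O)[C@H]1C[C@H](O)[C@@](C)(O)[C@@H](OC(=O)/C(C)=C\C)[C@H]1O | target

**Step count**
Total: 13 steps (10 on the main line, 1 for epoxide 16, 2 for angelaldehyde 20). Longest linear sequence: 10 steps (1–7, 9, 12, 13).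

**Three steps most likely to fail**

Step 9 (the proposed new coupling). The β-hydroxyalkyl radical may add to the methylene of the enal or of the product enone, decatungstate may abstract a carbinol C–H instead of the formyl C–H, and the bromide relay may stall. Known-chemistry fallback, setting out from 14 and returning at 18: Pinnick oxidation (NaClO2, NaH2PO4, 2-methylbut-2-ene) gives the acrylic acid F1, and 2,2′-dipyridyl disulfide with PPh3 converts it into the S-(pyridin-2-yl) thioester F2. Epoxide 16 is opened with LiI and AcOH to (S)-1-iodo-3-methylbutane-2,3-diol F3. A thermal nickel-catalysed reductive acyl–alkyl cross-electrophile coupling of F2 with F3 (NiCl2(dme), 4,4′-di-tert-butyl-2,2′-bipyridine, Zn powder, DMA) then gives 18.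

Step 12 (Evans–Tishchenko with a Z-enal). α,β-Unsaturated aldehydes are unusual hydride donors in this reaction, angelaldehyde can isomerise to tiglaldehyde before hydride transfer, and the C10 alkoxide could add to the enone methylene instead. Fallback, setting out from 18 and returning at 22: the standard Evans–Tishchenko reduction with acetaldehyde (SmI2 cat.) gives the anti C8-alcohol C10-acetate F4. TESOTf and 2,6-lutidine mask the C5 and C8 carbinols as the bis-triethylsilyl ether F5. K2CO3 in MeOH removes only the acetate to give the C10 alcohol F6, and Yamaguchi esterification with 9 gives the C10 angelate F7. HF·pyridine then removes all silyl groups to give 22 directly.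

Step 2 (Mitsunobu inversion of an α-hydroxy enone). The oxyphosphonium may eliminate towards the dienone and phenol, or the product may epimerise back to the trans isomer through the enediol. Fallback, setting out from 3 and returning at 4: Tf2O and pyridine at −78 °C give the triflate F8, which HCO2Cs with 18-crown-6 in toluene displaces by SN2 with inversion to give formate 4; this is methanolysed to 5 as in step 2.

**Further compounds**
F1 | step 9 | C8 carboxylic acid from 14 (2-substituted acrylic acid) | C=C(C(=O)O)[C@H]1C[C@H](O)[C@@](C)(O)[C@@H](OC(=O)/C(C)=C\C)[C@H]1O[Si](C)(C)C(C)(C)C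
F2 | step 9 | S-(pyridin-2-yl) thioester of F1 | C=C(C(=O)Sc1ccccn1)[C@H]1C[C@H](O)[C@@](C)(O)[C@@H](OC(=O)/C(C)=C\C)[C@H]1O[Si](C)(C)C(C)(C)C
F3 | step 9 | (S)-1-iodo-3-methylbutane-2,3-diol | CC(C)(O)[C@H](O)CI
F4 | step 12 | C10 acetate with anti (8R)-OH (21 with acetyl in place of the C10 angeloyl group) | C=C([C@H](O)C[C@@H](OC(C)=O)C(C)(C)O)[C@H]1C[C@H](O)[C@@](C)(O)[C@@H](OC(=O)/C(C)=C\C)[C@H]1O[Si](C)(C)C(C)(C)C
F5 | step 12 | 5,8-bis-O-triethylsilyl ether of F4 | C=C([C@H](O[Si](CC)(CC)CC)C[C@@H](OC(C)=O)C(C)(C)O)[C@H]1C[C@H](O[Si](CC)(CC)CC)[C@@](C)(O)[C@@H](OC(=O)/C(C)=C\C)[C@H]1O[Si](C)(C)C(C)(C)C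
F6 | step 12 | C10 alcohol from F5 | C=C([C@H](O[Si](CC)(CC)CC)C[C@@H](O)C(C)(C)O)[C@H]1C[C@H](O[Si](CC)(CC)CC)[C@@](C)(O)[C@@H](OC(=O)/C(C)=C\C)[C@H]1O[Si](C)(C)C(C)(C)C
F7 | step 12 | C10 angelate of F6 | C=C([C@H](O[Si](CC)(CC)CC)C[C@@H](OC(=O)/C(C)=C\C)C(C)(C)O)[C@H]1C[C@H](O[Si](CC)(CC)CC)[C@@](C)(O)[C@@H](OC(=O)/C(C)=C\C)[C@H]1O[Si](C)(C)C(C)(C)C
F8 | step 2 | trifluoromethanesulfonate of 3 | C=C(C)[C@H]1CC=C(C)C(=O)[C@@H]1OS(=O)(=O)C(F)(F)F
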